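**Retrosynthetic overview**
- Target 29 comes from the C2 carboxylic acid (borane reduction). The C2 hydrogen comes from dealkoxycarbonylation and epimerisation of a C2,C2-diester, and C3=C4 from a selenoxide elimination carried out while C2 is still quaternary.
- Ring B is the only ring formed: the malonate carbon becomes C2 and is inserted between C1 and C3. C1–C2 is made by 1,6-addition to the p-quinone methide of ring C, and C2–C3 by SN2 at an α-bromo ester.
- Feature used: C1 is the benzylic methine para to the 4'-OH of the pendant syringyl ring C (a latent quinone methide carbon), and C3 is α to the ester carbonyl. C2 with its CH2OH branch therefore sits in ring B between two carbons that can both be made electrophilic.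
- Precursor 15 comes from benzhydryl methyl ether 8 (aryllithium plus aldehyde) and methyl glycidate (C4–C3–CO2Me). Both arenes come from 4-bromo-2,6-dimethoxyphenol.

Key step: step 9

Numbering follows the target skeleton: C1 (aryl), C2 (CH2OH), C3 (CO2Me), C4 (=CH), ring A = C4a–C8a, ring C = pendant aryl.
Assumption: the sense of induction of the cinchona-derived catalyst in step 9 cannot be predicted with confidence for this di-ortho-substituted quinone methide; the quinine-derived catalyst or its quinidine-derived pseudoenantiomer is taken, whichever delivers the (1S) adduct.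

**Step 1**
Reactants: 1 4-bromo-2,6-dimethoxyphenol
Product: 2 5-bromo-1,3-dimethoxy-2-(methoxymethoxy)benzene
Conditions: NaH, MOMCl, THF/DMF, 0 °C → rt
Reagents that add atoms: chloromethyl methyl ether (MOMCl), COCCl
Why: Williamson-type O-alkylation of the sodium phenoxide gives a MOM acetal that masks the future C7 phenol against bases and organometallics until the final acid step.

**Step 2**
Reactants: 2 5-bromo-1,3-dimethoxy-2-(methoxymethoxy)benzene
Product: 4 6-bromo-2,4-dimethoxy-3-(methoxymethoxy)benzaldehyde, via aryllithium 3 (not isolated)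
Conditions: LDA, THF, −78 °C; DMF, −78 → 0 °C; aq. NH4Cl
Reagents that add atoms: N,N-dimethylformamide, CN(C)C=O
Why: Directed ortho-metalation: the two equivalent ring hydrogens lie between Br and OMe, so LDA removes one at −78 °C without bromine–lithium exchange and DMF formylates aryllithium 3, which places the future C1 carbon next to the bromide-bearing carbon that becomes C4a.

**Step 3**
Reactants: 1 4-bromo-2,6-dimethoxyphenol
Product: 5 (4-bromo-2,6-dimethoxyphenoxy)(tert-butyl)dimethylsilane
Conditions: TBSCl, imidazole, DMF, rt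
Reagents that add atoms: tert-butyldimethylsilyl chloride, CC(C)(C)[Si](C)(C)Cl
Why: O-silylation masks the ring C phenol for the two organolithium steps and can later be removed with fluoride under non-basic conditions.

**Step 4**
Reactants: 5 (4-bromo-2,6-dimethoxyphenoxy)(tert-butyl)dimethylsilane; 4 6-bromo-2,4-dimethoxy-3-(methoxymethoxy)benzaldehyde
Product: 8 rac-{4-[[6-bromo-2,4-dimethoxy-3-(methoxymethoxy)phenyl](methoxy)methyl]-2,6-dimethoxyphenoxy}(tert-butyl)dimethylsilane, via aryllithium 6 (not isolated), via benzhydrol 7 (not isolated)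
Conditions: n-BuLi, THF, −78 °C; then 4, −78 °C; aq. NH4Cl; crude in MeOH, CSA (cat.), rt
Reagents that add atoms: methanol, CO
Why: Bromine–lithium exchange on 5 and 1,2-addition of aryllithium 6 to the aldehyde give benzhydrol 7 (racemic, and this centre is later erased in the quinone methide), and acid-catalysed SN1 etherification in methanol caps it as a methyl ether that tolerates the next organometallic step and the Appel reaction yet still ionises for sulfone formation.

**Step 5**
Reactants: 8 benzhydryl methyl ether (aryl bromide); 9 methyl oxirane-2-carboxylate (methyl glycidate, racemic)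
Product: 12 methyl 3-{2-[{4-[(tert-butyldimethylsilyl)oxy]-3,5-dimethoxyphenyl}(methoxy)methyl]-3,5-dimethoxy-4-(methoxymethoxy)phenyl}-2-hydroxypropanoate (racemic diastereomer mixture), via aryllithium 10 (not isolated), via arylmagnesium bromide 11 (not isolated)
Conditions: t-BuLi (2 equiv), THF, −78 °C; MgBr2·OEt2; CuI (10 mol %), then 9, −40 → 0 °C; aq. NH4Cl
Reagents that add atoms: none
Why: Bromine–lithium exchange, transmetalation to magnesium and copper-catalysed SN2 opening of the glycidic ester at its unsubstituted CH2 terminus deliver C4, C3 with its hydroxyl and the ester in one operation; the new carbinol centre forms without control and is removed later.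

**Step 6**
Reactants: 12 α-hydroxy ester
Product: 13 methyl 2-bromo-3-{2-[{4-[(tert-butyldimethylsilyl)oxy]-3,5-dimethoxyphenyl}(methoxy)methyl]-3,5-dimethoxy-4-(methoxymethoxy)phenyl}propanoate (diastereomer mixture)
Conditions: PPh3, CBr4, CH2Cl2, 0 °C → rt
Reagents that add atoms: carbon tetrabromide, BrC(Br)(Br)Br
Why: Appel reaction: the alkoxyphosphonium of the secondary α-hydroxy ester is displaced by bromide under neutral conditions that leave the benzhydryl ether, the MOM acetal and the silyl ether alone; the configuration at C3 is irrelevant.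

**Step 7**
Reactants: 13 α-bromo ester
Product: 15 methyl 2-bromo-3-{2-[(4-hydroxy-3,5-dimethoxyphenyl)(4-methylbenzenesulfonyl)methyl]-3,5-dimethoxy-4-(methoxymethoxy)phenyl}propanoate (diastereomer mixture), via silyl sulfone 14 (not isolated)
Conditions: p-TolSO2H (freshly liberated from its sodium salt), CH2Cl2, rt; then HF·pyridine, THF, 0 °C → rt
Reagents that add atoms: p-toluenesulfinic acid, Cc1ccc(S(=O)O)cc1
Why: SN1 sulfonylation: the sulfinic acid ionises the doubly donor-stabilised benzhydryl methyl ether and sulfinate captures the cation at sulfur, and HF·pyridine then removes the aryl silyl ether without forming the phenoxide that would expel sulfinate prematurely.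

**Step 8**
Reactants: 16 3-tert-butoxy-3-oxopropanoic acid (mono-tert-butyl malonate)
Product: 17 allyl tert-butyl malonate (1-tert-butyl 3-prop-2-en-1-yl propanedioate)
Conditions: allyl bromide, KHCO3, DMF, rt
Reagents that add atoms: allyl bromide, C=CCBr
Why: O-alkylation of the carboxylate gives a malonate with two orthogonal esters, chosen because decarboxylative protonation at C2 is expected to place hydrogen anti to the C1 aryl group (cis), so an epimerisable C2 ester must remain after the allyl ester is removed.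

**Step 9**
Reactants: 15 sulfone with α-bromo ester; 17 allyl tert-butyl malonate
Product: 20 2-allyl 2-tert-butyl 3-methyl (1S)-1-(4-hydroxy-3,5-dimethoxyphenyl)-6,8-dimethoxy-7-(methoxymethoxy)-1,2,3,4-tetrahydronaphthalene-2,2,3-tricarboxylate (C2 and C3 epimers), via quinone methide 18 (not isolated), via 1,6-adduct 19 (not isolated)
Conditions: 17 (1.1 equiv), N-[3,5-bis(trifluoromethyl)benzyl]quininium or -quinidinium bromide carrying a 9-epi-aryl-urea hydrogen-bond donor (10 mol %, pseudoenantiomer chosen for 1S), Cs2CO3, toluene, −20 °C; then DMF, 0 °C → rt; cold aq. NH4Cl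
Reagents that add atoms: none
Why: Caesium carbonate deprotonates the phenol of 15 and the phenoxide expels p-toluenesulfinate, so both sulfone epimers give the same planar p-quinone methide 18; the catalyst-bound enolate of 17 adds 1,6 to its exocyclic carbon (C1) and rearomatises ring C to give 19, and once DMF is added the remaining malonate C–H is deprotonated and the carbanion displaces bromide at C3. The closest known reaction types are the phase-transfer-catalysed asymmetric 1,6-addition of malonates to p-quinone methides generated in situ from sulfones and the intramolecular alkylation of a malonate by an α-halo ester (Michael-initiated ring closure). Ring B closes by a 6-exo-tet SN2 displacement with inversion at C3. The one stereocentre that is kept, C1, is set by the chiral ammonium–urea catalyst, which holds the enolate as an ion pair and the quinone methide carbonyl by hydrogen bonding and so distinguishes the two faces of the exocyclic carbon, whereas C2 and C3 form as mixtures that converge later. The step needs 1,6-addition before any loss of HBr and substitution rather than E2 at the α-bromo ester: the quinone methide is by far the strongest electrophile at −20 °C, and the soft, weakly basic malonate anion tethered through a six-membered transition state favours SN2 over elimination.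

**Step 10**
Reactants: 20 tetralin tricarboxylate (free ring C phenol)
Product: 21 2-allyl 2-tert-butyl 3-methyl (1S)-1-[3,5-dimethoxy-4-(methoxymethoxy)phenyl]-6,8-dimethoxy-7-(methoxymethoxy)-1,2,3,4-tetrahydronaphthalene-2,2,3-tricarboxylate (C2 and C3 epimers)
Conditions: MOMCl, i-Pr2NEt, CH2Cl2, 0 °C → rt
Reagents that add atoms: chloromethyl methyl ether (MOMCl), COCCl
Why: O-alkylation of the hindered phenol to its MOM ether removes the acidic OH before enolate chemistry and shuts down retro-1,6-addition, which would racemise C1 through the quinone methide.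

**Step 11**
Reactants: 21 bis-MOM tetralin tricarboxylate
Product: 24 2-allyl 2-tert-butyl 3-methyl (1S)-1-[3,5-dimethoxy-4-(methoxymethoxy)phenyl]-6,8-dimethoxy-7-(methoxymethoxy)-1,2-dihydronaphthalene-2,2,3-tricarboxylate (C3=C4; C2 epimers), via selenide 22 (not isolated), via selenoxide 23 (not isolated)
Conditions: LDA, THF, −78 °C; PhSeBr, −78 → −40 °C; then 30 % H2O2, pyridine, CH2Cl2, 0 °C → rt
Reagents that add atoms: none
Why: α-Selenenylation of the C3 ester enolate followed by selenoxide syn-elimination: C3–H is the only enolisable position, and because C2 is quaternary the selenoxide can only take a hydrogen from C4, so the double bond forms at C3=C4 in conjugation with ring A.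

**Step 12**
Reactants: 24 dihydronaphthalene tricarboxylate
Product: 26 2-tert-butyl 3-methyl (1S)-1-[3,5-dimethoxy-4-(methoxymethoxy)phenyl]-6,8-dimethoxy-7-(methoxymethoxy)-1,2-dihydronaphthalene-2,3-dicarboxylate (C2 epimers), via half-acid 25 (not isolated)
Conditions: Pd(PPh3)4 (5 mol %), morpholine, THF, rt; then toluene, 80 °C
Reagents that add atoms: none
Why: Tsuji–Trost deallylation with morpholine as allyl acceptor frees the C2 malonic half-acid 25, which loses CO2 on warming through the ester dienol; protonation at C2 is not selective, hence the epimer mixture.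

**Step 13**
Reactants: 26 C2 epimer mixture
Product: 27 2-tert-butyl 3-methyl (1S,2R)-1-[3,5-dimethoxy-4-(methoxymethoxy)phenyl]-6,8-dimethoxy-7-(methoxymethoxy)-1,2-dihydronaphthalene-2,3-dicarboxylate (1,2-trans)
Conditions: DBU (0.3 equiv), toluene, rt, argon
Reagents that add atoms: none
Why: Base-mediated epimerisation through the ester dienolate under thermodynamic control: C2–H is α to the tert-butyl ester and allylic, reprotonation returns to C2, and the trans isomer should prevail because the C1 aryl group is held pseudoaxial by the C8 methoxy group while the C2 ester goes pseudoaxial on the opposite face to avoid A(1,2) strain with the C3 ester.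

**Step 14**
Reactants: 27 trans tert-butyl ester
Product: 28 (1S,2R)-7-hydroxy-1-(4-hydroxy-3,5-dimethoxyphenyl)-6,8-dimethoxy-3-(methoxycarbonyl)-1,2-dihydronaphthalene-2-carboxylic acid
Conditions: TFA/CH2Cl2/H2O, 0 °C → rt
Reagents that add atoms: none
Why: Acidolysis: E1 cleavage of the tert-butyl ester and hydrolysis of both MOM acetals occur in one operation with water as trap for the cations, and neither C1 nor C2 is enolised in acid.

**Step 15**
Reactants: 28 carboxylic acid
Product: 29 methyl (1S,2R)-7-hydroxy-1-(4-hydroxy-3,5-dimethoxyphenyl)-2-(hydroxymethyl)-6,8-dimethoxy-1,2-dihydronaphthalene-3-carboxylate (CNP0143100.1)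
Conditions: BH3·THF (excess), THF, 0 °C → rt; MeOH, then neutral aqueous work-up
Reagents that add atoms: none
Why: Chemoselective borane reduction of the carboxylic acid through its acyloxyborane is much faster than reduction of the conjugated methyl ester or hydroboration of the trisubstituted electron-poor C3=C4 bond, and no stereocentre is touched.

**Compound list**
1 | 4-bromo-2,6-dimethoxyphenol | COc1cc(Br)cc(OC)c1O | starting material
2 | 5-bromo-1,3-dimethoxy-2-(methoxymethoxy)benzene | COCOc1c(OC)cc(Br)cc1OC | intermediate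
3 | [6-bromo-2,4-dimethoxy-3-(methoxymethoxy)phenyl]lithium | [Li]c1c(Br)cc(OC)c(OCOC)c1OC | intermediate (not isolated)
4 | 6-bromo-2,4-dimethoxy-3-(methoxymethoxy)benzaldehyde | O=Cc1c(Br)cc(OC)c(OCOC)c1OC | intermediate
5 | (4-bromo-2,6-dimethoxyphenoxy)(tert-butyl)dimethylsilane | COc1cc(Br)cc(OC)c1O[Si](C)(C)C(C)(C)C | intermediate
6 | {4-[(tert-butyldimethylsilyl)oxy]-3,5-dimethoxyphenyl}lithium | [Li]c1cc(OC)c(O[Si](C)(C)C(C)(C)C)c(OC)c1 | intermediate (not isolated)
7 | rac-[6-bromo-2,4-dimethoxy-3-(methoxymethoxy)phenyl]{4-[(tert-butyldimethylsilyl)oxy]-3,5-dimethoxyphenyl}methanol | OC(c1c(Br)cc(OC)c(OCOC)c1OC)c1cc(OC)c(O[Si](C)(C)C(C)(C)C)c(OC)c1 | intermediate (not isolated)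
8 | rac-{4-[[6-bromo-2,4-dimethoxy-3-(methoxymethoxy)phenyl](methoxy)methyl]-2,6-dimethoxyphenoxy}(tert-butyl)dimethylsilane | COC(c1c(Br)cc(OC)c(OCOC)c1OC)c1cc(OC)c(O[Si](C)(C)C(C)(C)C)c(OC)c1 | intermediate
9 | methyl oxirane-2-carboxylate (methyl glycidate, racemic) | COC(=O)C1CO1 | starting material
10 | aryllithium from 8 (Li in place of Br) | COC(c1c([Li])cc(OC)c(OCOC)c1OC)c1cc(OC)c(O[Si](C)(C)C(C)(C)C)c(OC)c1 | intermediate (not isolated)
11 | arylmagnesium bromide from 8 (MgBr in place of Br) | COC(c1c([Mg]Br)cc(OC)c(OCOC)c1OC)c1cc(OC)c(O[Si](C)(C)C(C)(C)C)c(OC)c1 | intermediate (not isolated)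
12 | methyl 3-{2-[{4-[(tert-butyldimethylsilyl)oxy]-3,5-dimethoxyphenyl}(methoxy)methyl]-3,5-dimethoxy-4-(methoxymethoxy)phenyl}-2-hydroxypropanoate (diastereomer mixture) | COC(=O)C(O)Cc1cc(OC)c(OCOC)c(OC)c1C(OC)c1cc(OC)c(O[Si](C)(C)C(C)(C)C)c(OC)c1 | intermediate
13 | methyl 2-bromo-3-{2-[{4-[(tert-butyldimethylsilyl)oxy]-3,5-dimethoxyphenyl}(methoxy)methyl]-3,5-dimethoxy-4-(methoxymethoxy)phenyl}propanoate (diastereomer mixture) | COC(=O)C(Br)Cc1cc(OC)c(OCOC)c(OC)c1C(OC)c1cc(OC)c(O[Si](C)(C)C(C)(C)C)c(OC)c1 | intermediate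
14 | methyl 2-bromo-3-{2-[{4-[(tert-butyldimethylsilyl)oxy]-3,5-dimethoxyphenyl}(4-methylbenzenesulfonyl)methyl]-3,5-dimethoxy-4-(methoxymethoxy)phenyl}propanoate | COC(=O)C(Br)Cc1cc(OC)c(OCOC)c(OC)c1C(c1cc(OC)c(O[Si](C)(C)C(C)(C)C)c(OC)c1)S(=O)(=O)c1ccc(C)cc1 | intermediate (not isolated)
15 | methyl 2-bromo-3-{2-[(4-hydroxy-3,5-dimethoxyphenyl)(4-methylbenzenesulfonyl)methyl]-3,5-dimethoxy-4-(methoxymethoxy)phenyl}propanoate (diastereomer mixture) | COC(=O)C(Br)Cc1cc(OC)c(OCOC)c(OC)c1C(c1cc(OC)c(O)c(OC)c1)S(=O)(=O)c1ccc(C)cc1 | intermediate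
16 | 3-tert-butoxy-3-oxopropanoic acid (mono-tert-butyl malonate) | CC(C)(C)OC(=O)CC(=O)O | starting material
17 | allyl tert-butyl malonate | C=CCOC(=O)CC(=O)OC(C)(C)C | intermediate
18 | methyl 2-bromo-3-{2-[(3,5-dimethoxy-4-oxocyclohexa-2,5-dien-1-ylidene)methyl]-3,5-dimethoxy-4-(methoxymethoxy)phenyl}propanoate (p-quinone methide) | COC(=O)C(Br)Cc1cc(OC)c(OCOC)c(OC)c1C=C1C=C(OC)C(=O)C(OC)=C1 | intermediate (not isolated)
19 | 1-allyl 3-tert-butyl 2-[(S)-[2-(2-bromo-3-methoxy-3-oxopropyl)-4,6-dimethoxy-5-(methoxymethoxy)phenyl](4-hydroxy-3,5-dimethoxyphenyl)methyl]propanedioate | COC(=O)C(Br)Cc1cc(OC)c(OCOC)c(OC)c1[C@H](c1cc(OC)c(O)c(OC)c1)C(C(=O)OCC=C)C(=O)OC(C)(C)C | intermediate (not isolated)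
20 | 2-allyl 2-tert-butyl 3-methyl (1S)-1-(4-hydroxy-3,5-dimethoxyphenyl)-6,8-dimethoxy-7-(methoxymethoxy)-1,2,3,4-tetrahydronaphthalene-2,2,3-tricarboxylate (C2 and C3 epimers) | COC(=O)C1Cc2cc(OC)c(OCOC)c(OC)c2[C@H](c2cc(OC)c(O)c(OC)c2)C1(C(=O)OCC=C)C(=O)OC(C)(C)C | intermediate
21 | 2-allyl 2-tert-butyl 3-methyl (1S)-1-[3,5-dimethoxy-4-(methoxymethoxy)phenyl]-6,8-dimethoxy-7-(methoxymethoxy)-1,2,3,4-tetrahydronaphthalene-2,2,3-tricarboxylate (C2 and C3 epimers) | COC(=O)C1Cc2cc(OC)c(OCOC)c(OC)c2[C@H](c2cc(OC)c(OCOC)c(OC)c2)C1(C(=O)OCC=C)C(=O)OC(C)(C)C | intermediate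
22 | 3-(phenylselanyl) derivative of 21 | COC(=O)C1([Se]c3ccccc3)Cc2cc(OC)c(OCOC)c(OC)c2[C@H](c2cc(OC)c(OCOC)c(OC)c2)C1(C(=O)OCC=C)C(=O)OC(C)(C)C | intermediate (not isolated)
23 | 3-(phenylseleninyl) derivative of 21 (selenoxide) | COC(=O)C1([Se](=O)c3ccccc3)Cc2cc(OC)c(OCOC)c(OC)c2[C@H](c2cc(OC)c(OCOC)c(OC)c2)C1(C(=O)OCC=C)C(=O)OC(C)(C)C | intermediate (not isolated)
24 | 2-allyl 2-tert-butyl 3-methyl (1S)-1-[3,5-dimethoxy-4-(methoxymethoxy)phenyl]-6,8-dimethoxy-7-(methoxymethoxy)-1,2-dihydronaphthalene-2,2,3-tricarboxylate (C2 epimers) | COC(=O)C1=Cc2cc(OC)c(OCOC)c(OC)c2[C@H](c2cc(OC)c(OCOC)c(OC)c2)C1(C(=O)OCC=C)C(=O)OC(C)(C)C | intermediate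
25 | (1S)-2-(tert-butoxycarbonyl)-1-[3,5-dimethoxy-4-(methoxymethoxy)phenyl]-6,8-dimethoxy-3-(methoxycarbonyl)-7-(methoxymethoxy)-1,2-dihydronaphthalene-2-carboxylic acid (C2 epimers) | COC(=O)C1=Cc2cc(OC)c(OCOC)c(OC)c2[C@H](c2cc(OC)c(OCOC)c(OC)c2)C1(C(=O)O)C(=O)OC(C)(C)C | intermediate (not isolated)
26 | 2-tert-butyl 3-methyl (1S)-1-[3,5-dimethoxy-4-(methoxymethoxy)phenyl]-6,8-dimethoxy-7-(methoxymethoxy)-1,2-dihydronaphthalene-2,3-dicarboxylate (C2 epimers) | COC(=O)C1=Cc2cc(OC)c(OCOC)c(OC)c2[C@H](c2cc(OC)c(OCOC)c(OC)c2)C1C(=O)OC(C)(C)C | intermediate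
27 | 2-tert-butyl 3-methyl (1S,2R)-1-[3,5-dimethoxy-4-(methoxymethoxy)phenyl]-6,8-dimethoxy-7-(methoxymethoxy)-1,2-dihydronaphthalene-2,3-dicarboxylate (1,2-trans) | COC(=O)C1=Cc2cc(OC)c(OCOC)c(OC)c2[C@H](c2cc(OC)c(OCOC)c(OC)c2)[C@H]1C(=O)OC(C)(C)C | intermediate
28 | (1S,2R)-7-hydroxy-1-(4-hydroxy-3,5-dimethoxyphenyl)-6,8-dimethoxy-3-(methoxycarbonyl)-1,2-dihydronaphthalene-2-carboxylic acid | COC(=O)C1=Cc2cc(OC)c(O)c(OC)c2[C@H](c2cc(OC)c(O)c(OC)c2)[C@H]1C(=O)O | intermediate
29 | methyl (1S,2R)-7-hydroxy-1-(4-hydroxy-3,5-dimethoxyphenyl)-2-(hydroxymethyl)-6,8-dimethoxy-1,2-dihydronaphthalene-3-carboxylate | COC(=O)C1=Cc2cc(OC)c(O)c(OC)c2[C@H](c2cc(OC)c(O)c(OC)c2)[C@H]1CO | target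

**Step count**
Total: 15 steps. Longest linear sequence: 13 steps (1, 2, 4, 5, 6, 7, 9, 10, 11, 12, 13, 14, 15).

**Steps most likely to fail**

1. Step 9. Three processes may defeat it: E2 loss of HBr from the α-bromo ester, after which the tethered malonate would close a five-membered ring by Michael addition; poor facial selectivity at the crowded quinone methide; and erosion of the C1 configuration by retro-1,6-addition from the phenoxide. Fallback: the order of the two bond formations is reversed so that the crowded bond is made by conjugate addition and not by SN2. Setting out from 13, the sodium enolate of 17 (NaH, DMF, 0 °C) is alkylated intermolecularly to give 1-allyl 1-tert-butyl 2-methyl 3-{2-[{4-[(tert-butyldimethylsilyl)oxy]-3,5-dimethoxyphenyl}(methoxy)methyl]-3,5-dimethoxy-4-(methoxymethoxy)phenyl}propane-1,1,2-tricarboxylate F1. p-Toluenesulfinic acid then converts this into the silyl sulfone F2, and HF·pyridine gives the phenol sulfone F3. Treatment of F3 with the chiral ammonium–urea catalyst (the pseudoenantiomer that furnishes (1S)-20 from this substrate) and Cs2CO3 should generate the quinone methide and close ring B by an intramolecular 6-exo-trig 1,6-addition, which comes back to the route at 20.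

2. Step 13. The dienolate may be reprotonated at C4, which moves the double bond out of conjugation with ring A, or the equilibrium may not favour the trans epimer enough. Fallback: the C2 configuration is set at the aldehyde oxidation level under acid instead. Setting out from 24, deallylation (Pd(PPh3)4, morpholine) gives half-acid 25, which is isolated and reduced with BH3·THF to 2-tert-butyl 3-methyl (1S)-1-[3,5-dimethoxy-4-(methoxymethoxy)phenyl]-2-(hydroxymethyl)-6,8-dimethoxy-7-(methoxymethoxy)-1,2-dihydronaphthalene-2,3-dicarboxylate F4. Dess–Martin oxidation gives the 2-formyl ester F5. TFA/CH2Cl2/H2O then cleaves the tert-butyl ester and both MOM groups, the β-formyl acid loses CO2, and the aldehyde equilibrates through its enol to methyl (1S,2R)-2-formyl-7-hydroxy-1-(4-hydroxy-3,5-dimethoxyphenyl)-6,8-dimethoxy-1,2-dihydronaphthalene-3-carboxylate F6. NaBH4 in MeOH at −20 °C reduces the aldehyde and comes back to the route at 29.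

3. Step 5. The ortho-substituted aryl nucleophile may open the epoxide sluggishly or attack the ester of the glycidate or of the product. Fallback: the side chain is built by palladium chemistry and enolate bromination. Setting out from 8, a Heck reaction with methyl acrylate (Pd(OAc)2, P(o-tol)3, Et3N, DMF, 100 °C) gives methyl (E)-3-{2-[{4-[(tert-butyldimethylsilyl)oxy]-3,5-dimethoxyphenyl}(methoxy)methyl]-3,5-dimethoxy-4-(methoxymethoxy)phenyl}prop-2-enoate F7. Conjugate reduction (NiCl2·6H2O, NaBH4, MeOH, 0 °C) gives the saturated ester F8, and its lithium enolate (LDA, THF, −78 °C) is brominated with CBr4, which comes back to the route at 13.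

**Further compounds**
F1 | step 9 | 1-allyl 1-tert-butyl 2-methyl 3-{2-[{4-[(tert-butyldimethylsilyl)oxy]-3,5-dimethoxyphenyl}(methoxy)methyl]-3,5-dimethoxy-4-(methoxymethoxy)phenyl}propane-1,1,2-tricarboxylate | COC(=O)C(Cc1cc(OC)c(OCOC)c(OC)c1C(OC)c1cc(OC)c(O[Si](C)(C)C(C)(C)C)c(OC)c1)C(C(=O)OCC=C)C(=O)OC(C)(C)C
F2 | step 9 | 1-allyl 1-tert-butyl 2-methyl 3-{2-[{4-[(tert-butyldimethylsilyl)oxy]-3,5-dimethoxyphenyl}(4-methylbenzenesulfonyl)methyl]-3,5-dimethoxy-4-(methoxymethoxy)phenyl}propane-1,1,2-tricarboxylate | COC(=O)C(Cc1cc(OC)c(OCOC)c(OC)c1C(c1cc(OC)c(O[Si](C)(C)C(C)(C)C)c(OC)c1)S(=O)(=O)c1ccc(C)cc1)C(C(=O)OCC=C)C(=O)OC(C)(C)C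
F3 | step 9 | 1-allyl 1-tert-butyl 2-methyl 3-{2-[(4-hydroxy-3,5-dimethoxyphenyl)(4-methylbenzenesulfonyl)methyl]-3,5-dimethoxy-4-(methoxymethoxy)phenyl}propane-1,1,2-tricarboxylate | COC(=O)C(Cc1cc(OC)c(OCOC)c(OC)c1C(c1cc(OC)c(O)c(OC)c1)S(=O)(=O)c1ccc(C)cc1)C(C(=O)OCC=C)C(=O)OC(C)(C)C
F4 | step 13 | 2-tert-butyl 3-methyl (1S)-1-[3,5-dimethoxy-4-(methoxymethoxy)phenyl]-2-(hydroxymethyl)-6,8-dimethoxy-7-(methoxymethoxy)-1,2-dihydronaphthalene-2,3-dicarboxylate (C2 epimers) | COC(=O)C1=Cc2cc(OC)c(OCOC)c(OC)c2[C@H](c2cc(OC)c(OCOC)c(OC)c2)C1(CO)C(=O)OC(C)(C)C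
F5 | step 13 | 2-tert-butyl 3-methyl (1S)-1-[3,5-dimethoxy-4-(methoxymethoxy)phenyl]-2-formyl-6,8-dimethoxy-7-(methoxymethoxy)-1,2-dihydronaphthalene-2,3-dicarboxylate (C2 epimers) | COC(=O)C1=Cc2cc(OC)c(OCOC)c(OC)c2[C@H](c2cc(OC)c(OCOC)c(OC)c2)C1(C=O)C(=O)OC(C)(C)C
F6 | step 13 | methyl (1S,2R)-2-formyl-7-hydroxy-1-(4-hydroxy-3,5-dimethoxyphenyl)-6,8-dimethoxy-1,2-dihydronaphthalene-3-carboxylate | COC(=O)C1=Cc2cc(OC)c(O)c(OC)c2[C@H](c2cc(OC)c(O)c(OC)c2)[C@H]1C=O
F7 | step 5 | methyl (E)-3-{2-[{4-[(tert-butyldimethylsilyl)oxy]-3,5-dimethoxyphenyl}(methoxy)methyl]-3,5-dimethoxy-4-(methoxymethoxy)phenyl}prop-2-enoate | COC(=O)/C=C/c1cc(OC)c(OCOC)c(OC)c1C(OC)c1cc(OC)c(O[Si](C)(C)C(C)(C)C)c(OC)c1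
F8 | step 5 | methyl 3-{2-[{4-[(tert-butyldimethylsilyl)oxy]-3,5-dimethoxyphenyl}(methoxy)methyl]-3,5-dimethoxy-4-(methoxymethoxy)phenyl}propanoate | COC(=O)CCc1cc(OC)c(OCOC)c(OC)c1C(OC)c1cc(OC)c(O[Si](C)(C)C(C)(C)C)c(OC)c1
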